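**Retrosynthetic overview**
1. Feature: in pyran ring C of the upper (epiafzelechin) unit, O1 is the only atom between aromatic C8a (ring A) and C2. Without O1, ring C shrinks to the five-membered ring of a 3-arylindan-1-one that already contains C4 and the C4–C8' bond to the lower epicatechin unit.
2. Target ⇒ perbenzylated 6'-bromo dimer ⇒ (C2–O1 Mitsunobu closure with inversion, chelate-controlled ketone reduction, aryl Grignard on a Weinreb amide, enolate hydroxylation anti to the C4 aryl) ⇒ 4-arylchroman-2-one.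
3. 4-Arylchroman-2-one ⇒ Baeyer–Villiger oxygen insertion (indanone C7a migrates; O1–C2 and O1–C8a are made) ⇒ (3R)-3-arylindan-1-one whose only free ring A' position, C6', is capped with bromine.
4. Indanone ⇒ asymmetric reductive Heck closure ⇒ 2'-bromochalcone ⇒ Claisen–Schmidt union of penta-O-benzylepicatechin-8-carbaldehyde with 2-bromo-3,5-bis(benzyloxy)acetophenone.
5. Ring order: rings A', C', B' come with epicatechin and ring A with the acetophenone. The five-membered carbocycle forms in step 7, is expanded to the ring C lactone in step 9, is opened in step 12 to bring in ring B, and is closed as the pyran ring C in step 16.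

Key step: step 9

Numbering: free-standing epicatechin derivatives carry the usual flavan locants. After the union the lower unit is primed (C6', C8', ring A'), and from step 9 on the upper unit carries flavan locants (O1, C2, C3, C4, C4a, C8a). "Penta-O-benzylepicatechin-8-yl" means (2R,3R)-3,5,7-tris(benzyloxy)-2-[3,4-bis(benzyloxy)phenyl]chroman-8-yl.
Assumption: the ligand enantiomer written in step 7 is taken to be the one that gives the (3R)-indanone; if the sense of induction is the opposite, its equally available mirror image is used.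

**Step 1**
Reactants: 1 (−)-epicatechin
Product: 2 5,7,3',4'-tetra-O-benzylepicatechin
Conditions: BnBr (4.4 equiv), K2CO3, DMF, 0 °C → rt, N2
Reagents that add atoms: benzyl bromide, BrCc1ccccc1
Why: Williamson etherification in which K2CO3 ionises only the four phenols, so the C3 alcohol stays free, and the mild base under inert gas avoids the C2 epimerisation that stronger base causes in free flavan-3-ols.

**Step 2**
Reactants: 2 5,7,3',4'-tetra-O-benzylepicatechin
Product: 3 8-bromo-5,7,3',4'-tetra-O-benzylepicatechin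
Conditions: NBS (1.0 equiv), CH2Cl2, −78 °C → rt
Reagents that add atoms: N-bromosuccinimide, O=C1CCC(=O)N1Br
Why: Electrophilic aromatic bromination, in which the phloroglucinol-type ring A is by far the most nucleophilic arene and C8 of the tetrabenzyl ether is known to react ahead of C6 with one equivalent of NBS at low temperature.

**Step 3**
Reactants: 3 8-bromo-5,7,3',4'-tetra-O-benzylepicatechin
Product: 4 8-bromo-3,5,7,3',4'-penta-O-benzylepicatechin
Conditions: NaH, BnBr, DMF, 0 °C → rt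
Reagents that add atoms: benzyl bromide, BrCc1ccccc1
Why: Williamson etherification of the secondary alkoxide, which is safe for C2 because no phenol is free any more and the quinone-methide path to epimerisation is closed.

**Step 4**
Reactants: 4 8-bromo-3,5,7,3',4'-penta-O-benzylepicatechin
Product: 6 penta-O-benzylepicatechin-8-carbaldehyde, via 8-lithio-penta-O-benzylepicatechin 5 (not isolated)
Conditions: n-BuLi, THF, −78 °C; DMF, −78 → 0 °C; H2O
Reagents that add atoms: N,N-dimethylformamide, CN(C)C=O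
Why: Bromine–lithium exchange, assisted by the two flanking oxygens and faster at −78 °C than benzylic deprotonation, followed by formylation of the aryllithium with DMF (Bouveault-type aldehyde synthesis), which fixes the carbon substituent at C8.

**Step 5**
Reactants: 7 3',5'-dibenzyloxyacetophenone
Product: 8 1-[3,5-bis(benzyloxy)-2-bromophenyl]ethan-1-one
Conditions: NBS (1.0 equiv), MeCN, 0 °C → rt, dark
Reagents that add atoms: N-bromosuccinimide, O=C1CCC(=O)N1Br
Why: Electrophilic aromatic bromination in polar MeCN goes to the ring and not to the acetyl CH3, and to C2 (para to one ether, ortho to the other) rather than to the crowded C4 between both ethers, as is known for 3,5-dialkoxyaryl carbonyl compounds.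

**Step 6**
Reactants: 6 penta-O-benzylepicatechin-8-carbaldehyde; 8 1-[3,5-bis(benzyloxy)-2-bromophenyl]ethan-1-one
Product: 9 (E)-1-[3,5-bis(benzyloxy)-2-bromophenyl]-3-(penta-O-benzylepicatechin-8-yl)prop-2-en-1-one
Conditions: KOH, EtOH–THF, rt → 40 °C
Reagents that add atoms: none
Why: Claisen–Schmidt condensation in which only 8 can enolise and only 6 can accept, E1cB loss of water gives the conjugated (E)-enone for steric reasons, and hydroxide finds nothing else to attack because every phenol is etherified.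

**Step 7**
Reactants: 9 (E)-2'-bromochalcone
Product: 10 (3R)-4,6-bis(benzyloxy)-3-(penta-O-benzylepicatechin-8-yl)indan-1-one
Conditions: Pd(OAc)2 (10 mol %), (R)-3,5-Xyl-MeO-BIPHEP (12 mol %), HCO2H (slow addition), iPr2NEt, DMF, 90 °C
Reagents that add atoms: none
Why: Asymmetric reductive Heck cyclisation known for 2'-halochalcones, in which zerovalent palladium inserts into the C–Br bond activated by the ortho acyl group, the aryl–palladium species adds to the enone β-carbon (formal 5-endo closure) on the face chosen by the chiral bisphosphine and so sets C3 as (R), and the palladium enolate is protonated while formate returns divalent palladium to the zerovalent state.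

**Step 8**
Reactants: 10 (3R)-4,6-bis(benzyloxy)-3-(penta-O-benzylepicatechin-8-yl)indan-1-one
Product: 11 (3R)-4,6-bis(benzyloxy)-3-(penta-O-benzyl-6-bromoepicatechin-8-yl)indan-1-one
Conditions: NBS (1.05 equiv), CH2Cl2, −40 → 0 °C, dark
Reagents that add atoms: N-bromosuccinimide, O=C1CCC(=O)N1Br
Why: Electrophilic aromatic bromination that should cap only C6', the single free position of the trialkoxy ring A', because both free positions of the indanone arene are ortho or para to the acyl group and deactivated; the bromine is a spectator that leaves in step 17.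

**Step 9**
Reactants: 11 (3R)-4,6-bis(benzyloxy)-3-(penta-O-benzyl-6-bromoepicatechin-8-yl)indan-1-one
Product: 13 (4R)-5,7-bis(benzyloxy)-4-(penta-O-benzyl-6-bromoepicatechin-8-yl)chroman-2-one, via Criegee adduct 12 (not isolated)
Conditions: m-CPBA (3 equiv), Na2HPO4, CH2Cl2, 0 °C → rt, dark
Reagents that add atoms: 3-chloroperbenzoic acid, OOC(=O)c1cccc(Cl)c1
Why: The peracid adds to the C1 ketone (this makes the future O1–C2 bond) to give Criegee adduct 12, and the aryl carbon C7a, lying anti to the O–O bond, then shifts from C1 to that oxygen while 3-chlorobenzoate leaves (this makes O1–C8a). The closest known reaction is the Baeyer–Villiger oxidation of 1-indanones, 3-aryl-1-indanones included, to 3,4-dihydrocoumarins. Ring C is closed by ring expansion, a 1,2-shift that turns the five-membered ketone into the six-membered lactone, not by cyclisation of an open chain. No stereocentre is made, and C4, two bonds away from the reacting carbon, keeps its (R) configuration. Aryl must migrate ahead of the C2 methylene (indanone locant): both benzyloxy groups are meta to C7a and lend no push, so the step rests on the intrinsic aryl-over-primary-alkyl order of 1-indanones, helped by π participation of the arene and by the ortho alkyl branch, and C3 (flavan locant) stays free of oxygen until step 10 because an α-oxygenated carbon would out-migrate the arene. The ketone must react ahead of the arenes: the same meta relationship keeps C1 from being a sluggish vinylogous ester, the one unsubstituted carbon of the most electron-rich ring (C6') is blocked by bromine, and the phosphate buffer takes away the acid that would speed up arene hydroxylation and heterolysis of the C4–C8' bond.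

**Step 10**
Reactants: 13 (4R)-5,7-bis(benzyloxy)-4-(penta-O-benzyl-6-bromoepicatechin-8-yl)chroman-2-one
Product: 15 (3R,4R)-3-hydroxy lactone, via potassium enolate 14 (not isolated)
Conditions: KN(SiMe3)2, THF, −78 °C; 2-(phenylsulfonyl)-3-phenyloxaziridine, −78 °C; AcOH
Reagents that add atoms: 2-(phenylsulfonyl)-3-phenyloxaziridine, O=S(=O)(c1ccccc1)N1OC1c1ccccc1
Why: Davis-type enolate hydroxylation, in which enolate 14 is planar at C3 and its face syn to the pseudoaxial C4 aryl group is shielded, so oxygen arrives anti to that group and sets C3 as (R), 3,4-trans.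

**Step 11**
Reactants: 15 (3R,4R)-3-hydroxy lactone
Product: 16 (3R,4R)-3-benzyloxy lactone
Conditions: BnBr, Ag2O, 4 Å MS, CH2Cl2, rt, dark
Reagents that add atoms: benzyl bromide, BrCc1ccccc1
Why: Ag2O-promoted Williamson-type benzylation, as used for α-hydroxy esters, works without free base so that C3 does not epimerise and the aryl lactone does not open, and the ether keeps the C3 oxygen out of step 16 while it can still chelate in step 14.

**Step 12**
Reactants: 16 (3R,4R)-3-benzyloxy lactone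
Product: 18 O-TBS-protected Weinreb amide, via phenolic Weinreb amide 17 (not isolated)
Conditions: MeNH(OMe)·HCl, AlMe3, CH2Cl2, 0 °C → rt; aq. potassium sodium tartrate; crude 17, TBSOTf, 2,6-lutidine, CH2Cl2, 0 °C
Reagents that add atoms: N,O-dimethylhydroxylamine hydrochloride, CNOC.Cl; tert-butyldimethylsilyl triflate, CC(C)(C)[Si](C)(C)OS(=O)(=O)C(F)(F)F
Why: Aluminium-amide aminolysis of the activated aryl ester gives the Weinreb amide without touching C3, and the freed C8a phenol, which sits in a crowded trimethyl-lock-like array that favours re-lactonisation, is silylated at once.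

**Step 13**
Reactants: 18 O-TBS-protected Weinreb amide; 19 4-benzyloxybromobenzene
Product: 21 4-benzyloxyphenyl ketone, via 4-benzyloxyphenylmagnesium bromide 20 (not isolated)
Conditions: 19, Mg, THF, reflux; then 18, THF, 0 °C → rt; H2O
Reagents that add atoms: none
Why: Weinreb ketone synthesis, in which Grignard reagent 20 adds only once because the magnesium-chelated tetrahedral adduct lasts until work-up, while the hexasubstituted aryl bromide, the silyl ether and C3 are not touched at this temperature.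

**Step 14**
Reactants: 21 4-benzyloxyphenyl ketone
Product: 22 2,3-anti benzylic alcohol with C2 (S)
Conditions: Zn(BH4)2, Et2O–CH2Cl2, −40 → 0 °C
Reagents that add atoms: none
Why: Chelation-controlled (Cram-chelate) reduction, in which zinc bridges the ketone oxygen and the C3 benzyloxy oxygen and hydride enters from the side of H3, away from the bulky C4 carbon, which gives the 2,3-anti alcohol with C2 (S).

**Step 15**
Reactants: 22 2,3-anti benzylic alcohol
Product: 23 C8a phenol with free C2 alcohol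
Conditions: Bu4NF, AcOH, THF, 0 °C
Reagents that add atoms: none
Why: Fluoride-mediated desilylation cleaves the aryl silyl ether fast and selectively, and the acetic acid buffer keeps the phenoxide and the sensitive 4-alkoxybenzylic alcohol from reacting prematurely.

**Step 16**
Reactants: 23 C8a phenol with free C2 alcohol
Product: 24 nona-O-benzyl-6'-bromo-epiafzelechin-(4β→8)-epicatechin
Conditions: PPh3, DIAD, toluene, 0 °C → rt
Reagents that add atoms: none
Why: Intramolecular Mitsunobu etherification (6-exo-tet SN2), in which only the C2 hydroxyl can be activated, the C8a phenol is the acidic partner, backside displacement inverts C2 from (S) to (R) to give the 2,3-cis-3,4-trans ring C, and the apolar solvent and low temperature disfavour ionisation of the oxyphosphonium ion.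

**Step 17**
Reactants: 24 nona-O-benzyl-6'-bromo-epiafzelechin-(4β→8)-epicatechin
Product: 25 (−)-epiafzelechin-(4β→8)-(−)-epicatechin
Conditions: H2 (1 atm), Pd(OH)2/C, Et3N (1 equiv), THF–MeOH–H2O, rt
Reagents that add atoms: none
Why: Catalytic hydrogenolysis removes the nine benzyl ethers and hydrodebrominates C6' in one operation, Et3N takes up the HBr that could otherwise cleave the acid-labile C4–C8' bond, and no stereocentre is affected.

**Compound list**
1 | (−)-epicatechin, (2R,3R)-2-(3,4-dihydroxyphenyl)chroman-3,5,7-triol | O[C@@H]1Cc2c(O)cc(O)cc2O[C@@H]1c1ccc(O)c(O)c1 | starting material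
2 | (2R,3R)-5,7,3',4'-tetra-O-benzylepicatechin (3-OH free) | O[C@@H]1Cc2c(OCc3ccccc3)cc(OCc3ccccc3)cc2O[C@@H]1c1ccc(OCc2ccccc2)c(OCc2ccccc2)c1 | intermediate
3 | (2R,3R)-8-bromo-5,7,3',4'-tetra-O-benzylepicatechin | O[C@@H]1Cc2c(OCc3ccccc3)cc(OCc3ccccc3)c(Br)c2O[C@@H]1c1ccc(OCc2ccccc2)c(OCc2ccccc2)c1 | intermediate
4 | (2R,3R)-8-bromo-3,5,7,3',4'-penta-O-benzylepicatechin | Brc3c(OCc5ccccc5)cc(OCc5ccccc5)c4c3O[C@H](c3ccc(OCc5ccccc5)c(OCc5ccccc5)c3)[C@H](OCc5ccccc5)C4 | intermediate
5 | (2R,3R)-8-lithio-3,5,7,3',4'-penta-O-benzylepicatechin | [Li]c3c(OCc5ccccc5)cc(OCc5ccccc5)c4c3O[C@H](c3ccc(OCc5ccccc5)c(OCc5ccccc5)c3)[C@H](OCc5ccccc5)C4 | intermediate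
6 | (2R,3R)-3,5,7,3',4'-penta-O-benzylepicatechin-8-carbaldehyde | O=Cc3c(OCc5ccccc5)cc(OCc5ccccc5)c4c3O[C@H](c3ccc(OCc5ccccc5)c(OCc5ccccc5)c3)[C@H](OCc5ccccc5)C4 | intermediate
7 | 3',5'-dibenzyloxyacetophenone | CC(=O)c1cc(OCc2ccccc2)cc(OCc2ccccc2)c1 | starting material
8 | 1-[3,5-bis(benzyloxy)-2-bromophenyl]ethan-1-one | CC(=O)c1cc(OCc2ccccc2)cc(OCc2ccccc2)c1Br | intermediate
9 | (E)-1-[3,5-bis(benzyloxy)-2-bromophenyl]-3-(penta-O-benzylepicatechin-8-yl)prop-2-en-1-one | O=C(/C=C/c3c(OCc5ccccc5)cc(OCc5ccccc5)c4c3O[C@H](c3ccc(OCc5ccccc5)c(OCc5ccccc5)c3)[C@H](OCc5ccccc5)C4)c1cc(OCc5ccccc5)cc(OCc5ccccc5)c1Br | intermediate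
10 | (3R)-4,6-bis(benzyloxy)-3-(penta-O-benzylepicatechin-8-yl)indan-1-one | O=C1C[C@@H](c3c(OCc5ccccc5)cc(OCc5ccccc5)c4c3O[C@H](c3ccc(OCc5ccccc5)c(OCc5ccccc5)c3)[C@H](OCc5ccccc5)C4)c2c1cc(OCc5ccccc5)cc2OCc5ccccc5 | intermediate
11 | (3R)-4,6-bis(benzyloxy)-3-(penta-O-benzyl-6-bromoepicatechin-8-yl)indan-1-one | O=C1C[C@@H](c3c(OCc5ccccc5)c(Br)c(OCc5ccccc5)c4c3O[C@H](c3ccc(OCc5ccccc5)c(OCc5ccccc5)c3)[C@H](OCc5ccccc5)C4)c2c1cc(OCc5ccccc5)cc2OCc5ccccc5 | intermediate
12 | Criegee adduct: 1-hydroxy-1-(3-chlorobenzoylperoxy) derivative of 11 (C1 undefined, C3 R) | OC1(OOC(=O)c6cccc(Cl)c6)C[C@@H](c3c(OCc5ccccc5)c(Br)c(OCc5ccccc5)c4c3O[C@H](c3ccc(OCc5ccccc5)c(OCc5ccccc5)c3)[C@H](OCc5ccccc5)C4)c2c1cc(OCc5ccccc5)cc2OCc5ccccc5 | intermediate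
13 | (4R)-5,7-bis(benzyloxy)-4-(penta-O-benzyl-6-bromoepicatechin-8-yl)chroman-2-one | O=C1C[C@@H](c3c(OCc5ccccc5)c(Br)c(OCc5ccccc5)c4c3O[C@H](c3ccc(OCc5ccccc5)c(OCc5ccccc5)c3)[C@H](OCc5ccccc5)C4)c2c(O1)cc(OCc5ccccc5)cc2OCc5ccccc5 | intermediate
14 | potassium enolate of 13 (C2–C3 enolate, C4 R) | [K+].[O-]C1=C[C@@H](c3c(OCc5ccccc5)c(Br)c(OCc5ccccc5)c4c3O[C@H](c3ccc(OCc5ccccc5)c(OCc5ccccc5)c3)[C@H](OCc5ccccc5)C4)c2c(O1)cc(OCc5ccccc5)cc2OCc5ccccc5 | intermediate
15 | (3R,4R)-5,7-bis(benzyloxy)-3-hydroxy-4-(penta-O-benzyl-6-bromoepicatechin-8-yl)chroman-2-one (3,4-trans) | O=C1[C@H](O)[C@@H](c3c(OCc5ccccc5)c(Br)c(OCc5ccccc5)c4c3O[C@H](c3ccc(OCc5ccccc5)c(OCc5ccccc5)c3)[C@H](OCc5ccccc5)C4)c2c(O1)cc(OCc5ccccc5)cc2OCc5ccccc5 | intermediate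
16 | (3R,4R)-3,5,7-tris(benzyloxy)-4-(penta-O-benzyl-6-bromoepicatechin-8-yl)chroman-2-one | O=C1[C@H](OCc5ccccc5)[C@@H](c3c(OCc5ccccc5)c(Br)c(OCc5ccccc5)c4c3O[C@H](c3ccc(OCc5ccccc5)c(OCc5ccccc5)c3)[C@H](OCc5ccccc5)C4)c2c(O1)cc(OCc5ccccc5)cc2OCc5ccccc5 | intermediate
17 | (2R,3R)-2-benzyloxy-3-[2,4-bis(benzyloxy)-6-hydroxyphenyl]-N-methoxy-N-methyl-3-(penta-O-benzyl-6-bromoepicatechin-8-yl)propanamide | CON(C)C(=O)[C@H](OCc5ccccc5)[C@@H](c3c(OCc5ccccc5)c(Br)c(OCc5ccccc5)c4c3O[C@H](c3ccc(OCc5ccccc5)c(OCc5ccccc5)c3)[C@H](OCc5ccccc5)C4)c2c(O)cc(OCc5ccccc5)cc2OCc5ccccc5 | intermediate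
18 | (2R,3S)-2-benzyloxy-3-[2,4-bis(benzyloxy)-6-(tert-butyldimethylsilyloxy)phenyl]-N-methoxy-N-methyl-3-(penta-O-benzyl-6-bromoepicatechin-8-yl)propanamide (C3 unchanged in space; the descriptor changes only through the CIP rank of O–Si) | CON(C)C(=O)[C@H](OCc5ccccc5)[C@@H](c3c(OCc5ccccc5)c(Br)c(OCc5ccccc5)c4c3O[C@H](c3ccc(OCc5ccccc5)c(OCc5ccccc5)c3)[C@H](OCc5ccccc5)C4)c2c(O[Si](C)(C)C(C)(C)C)cc(OCc5ccccc5)cc2OCc5ccccc5 | intermediate
19 | 4-benzyloxybromobenzene | Brc1ccc(OCc2ccccc2)cc1 | starting material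
20 | 4-benzyloxyphenylmagnesium bromide | Br[Mg]c1ccc(OCc2ccccc2)cc1 | intermediate
21 | (2R,3S)-2-benzyloxy-1-(4-benzyloxyphenyl)-3-[2,4-bis(benzyloxy)-6-(tert-butyldimethylsilyloxy)phenyl]-3-(penta-O-benzyl-6-bromoepicatechin-8-yl)propan-1-one | O=C(c1ccc(OCc5ccccc5)cc1)[C@H](OCc5ccccc5)[C@@H](c3c(OCc5ccccc5)c(Br)c(OCc5ccccc5)c4c3O[C@H](c3ccc(OCc5ccccc5)c(OCc5ccccc5)c3)[C@H](OCc5ccccc5)C4)c2c(O[Si](C)(C)C(C)(C)C)cc(OCc5ccccc5)cc2OCc5ccccc5 | intermediate
22 | (1S,2R,3S)-propan-1-ol from 21 (1,2-anti; flavan C2 S, C3 R) | O[C@@H](c1ccc(OCc5ccccc5)cc1)[C@H](OCc5ccccc5)[C@@H](c3c(OCc5ccccc5)c(Br)c(OCc5ccccc5)c4c3O[C@H](c3ccc(OCc5ccccc5)c(OCc5ccccc5)c3)[C@H](OCc5ccccc5)C4)c2c(O[Si](C)(C)C(C)(C)C)cc(OCc5ccccc5)cc2OCc5ccccc5 | intermediate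
23 | (1S,2R,3R)-2-benzyloxy-1-(4-benzyloxyphenyl)-3-[2,4-bis(benzyloxy)-6-hydroxyphenyl]-3-(penta-O-benzyl-6-bromoepicatechin-8-yl)propan-1-ol | O[C@@H](c1ccc(OCc5ccccc5)cc1)[C@H](OCc5ccccc5)[C@@H](c3c(OCc5ccccc5)c(Br)c(OCc5ccccc5)c4c3O[C@H](c3ccc(OCc5ccccc5)c(OCc5ccccc5)c3)[C@H](OCc5ccccc5)C4)c2c(O)cc(OCc5ccccc5)cc2OCc5ccccc5 | intermediate
24 | (2R,3R,4R)-3,5,7-tris(benzyloxy)-2-(4-benzyloxyphenyl)-4-(penta-O-benzyl-6-bromoepicatechin-8-yl)chroman (2,3-cis-3,4-trans) | c1ccccc1COc1ccc([C@H]2Oc3cc(OCc5ccccc5)cc(OCc5ccccc5)c3[C@H](c3c(OCc5ccccc5)c(Br)c(OCc5ccccc5)c4c3O[C@H](c3ccc(OCc5ccccc5)c(OCc5ccccc5)c3)[C@H](OCc5ccccc5)C4)[C@H]2OCc5ccccc5)cc1 | intermediate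
25 | (−)-epiafzelechin-(4β→8)-(−)-epicatechin (2R,3R,4R,2'R,3'R) | Oc1ccc([C@H]2Oc3cc(O)cc(O)c3[C@H](c3c(O)cc(O)c4c3O[C@H](c3ccc(O)c(O)c3)[C@H](O)C4)[C@H]2O)cc1 | target

**Total step count:** 17. **Longest linear sequence:** 16 steps (from 1 through steps 1–4 and 6–17).

**Three steps most likely to fail**

1. Step 9.
 - What may go wrong: the arene that has to migrate has no ortho or para donor. Rearrangement of the Criegee adduct may therefore be slow enough for methylene migration and for over-oxidation of the benzyloxyarenes (ring A of the lactone included) to compete.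
 - The fallback builds the lactone without any oxidant and sets out from aldehyde 6. Knoevenagel condensation with Meldrum's acid (piperidine, AcOH, toluene, rt) should give the arylidene Meldrum's acid F1.
 - F1 is then annulated with commercial 3,5-bis(benzyloxy)phenol (Oc1cc(OCc2ccccc2)cc(OCc2ccccc2)c1) under Yb(OTf)3 catalysis in hot MeNO2. This is a Friedel–Crafts-type conjugate addition through the carbon ortho to OH, followed by lactonisation with loss of acetone and CO2. It should give the uncapped lactone (4R)-5,7-bis(benzyloxy)-4-(penta-O-benzylepicatechin-8-yl)chroman-2-one F2.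
 - Here C4 is set only by the resident stereocentres, so the C4 epimer would have to be removed by chromatography.
 - Bromination at C6' (NBS, CH2Cl2, −40 °C) brings the material back to the route at 13. Ring A, whose para oxygen is acylated, is the less nucleophilic ring.

2. Step 7.
 - What may go wrong: formate may reduce the aryl–palladium intermediate before it inserts at the crowded β-carbon (hydrodebromination). Facial selectivity may also suffer from the two ortho substituents of the β-aryl group.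
 - The fallback replaces the palladium hydride manifold by a rhodium-catalysed conjugate addition and sets out from 9. Miyaura borylation (Pd(dppf)Cl2, B2pin2, KOAc, dioxane, 80 °C) should give the pinacol boronate chalcone F3.
 - Asymmetric intramolecular 1,4-addition of the arylboronate to the enone ([Rh(C2H4)2Cl]2, chiral phosphoramidite or BINAP ligand, aq. K3PO4, toluene), a known route to 3-arylindanones, closes the five-membered ring and comes back to the route at 10.

3. Step 16.
 - What may go wrong: the oxyphosphonium ion sits on a 4-benzyloxybenzylic carbon and may ionise. Closure would then run partly through a cation, the C2 configuration would be eroded, and the all-equatorial 2,3-trans arrangement would compete.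
 - The fallback removes the para donor during the closure and sets out from Weinreb amide 18. 4-Iodophenol is acylated (PivCl, Et3N, CH2Cl2) to 4-iodophenyl pivalate F4.
 - Iodine–magnesium exchange (iPrMgCl, THF, −20 °C) gives 4-(pivaloyloxy)phenylmagnesium chloride F5, and its addition to 18 gives the 4-pivaloyloxyphenyl ketone F6.
 - Zn(BH4)2 reduction as in step 14 should give the anti alcohol F7, and Bu4NF/AcOH the phenol F8.
 - The Mitsunobu closure, now at a benzylic carbon without a strong donor, should give the flavan pivalate F9 by clean inversion.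
 - iBu2AlH (CH2Cl2, −78 °C) removes the pivalate without base, which avoids C2 epimerisation through a ring B quinone methide, and gives the 4'-phenol F10.
 - Hydrogenolysis under the conditions of step 17 comes back to the route at 25.

**Further compounds**
F1 | step 9 | 2,2-dimethyl-5-[(penta-O-benzylepicatechin-8-yl)methylidene]-1,3-dioxane-4,6-dione | CC1(C)OC(=O)C(=Cc3c(OCc5ccccc5)cc(OCc5ccccc5)c4c3O[C@H](c3ccc(OCc5ccccc5)c(OCc5ccccc5)c3)[C@H](OCc5ccccc5)C4)C(=O)O1
F2 | step 9 | (4R)-5,7-bis(benzyloxy)-4-(penta-O-benzylepicatechin-8-yl)chroman-2-one | O=C1C[C@@H](c3c(OCc5ccccc5)cc(OCc5ccccc5)c4c3O[C@H](c3ccc(OCc5ccccc5)c(OCc5ccccc5)c3)[C@H](OCc5ccccc5)C4)c2c(O1)cc(OCc5ccccc5)cc2OCc5ccccc5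
F3 | step 7 | (E)-1-[3,5-bis(benzyloxy)-2-(4,4,5,5-tetramethyl-1,3,2-dioxaborolan-2-yl)phenyl]-3-(penta-O-benzylepicatechin-8-yl)prop-2-en-1-one | O=C(/C=C/c3c(OCc5ccccc5)cc(OCc5ccccc5)c4c3O[C@H](c3ccc(OCc5ccccc5)c(OCc5ccccc5)c3)[C@H](OCc5ccccc5)C4)c1cc(OCc5ccccc5)cc(OCc5ccccc5)c1B6OC(C)(C)C(C)(C)O6
F4 | step 16 | 4-iodophenyl pivalate | CC(C)(C)C(=O)Oc1ccc(I)cc1
F5 | step 16 | 4-(pivaloyloxy)phenylmagnesium chloride | CC(C)(C)C(=O)Oc1ccc([Mg]Cl)cc1
F6 | step 16 | analogue of 21 with 4-pivaloyloxyphenyl in place of 4-benzyloxyphenyl | O=C(c1ccc(OC(=O)C(C)(C)C)cc1)[C@H](OCc5ccccc5)[C@@H](c3c(OCc5ccccc5)c(Br)c(OCc5ccccc5)c4c3O[C@H](c3ccc(OCc5ccccc5)c(OCc5ccccc5)c3)[C@H](OCc5ccccc5)C4)c2c(O[Si](C)(C)C(C)(C)C)cc(OCc5ccccc5)cc2OCc5ccccc5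
F7 | step 16 | analogue of 22 with 4-pivaloyloxyphenyl (1,2-anti alcohol) | O[C@@H](c1ccc(OC(=O)C(C)(C)C)cc1)[C@H](OCc5ccccc5)[C@@H](c3c(OCc5ccccc5)c(Br)c(OCc5ccccc5)c4c3O[C@H](c3ccc(OCc5ccccc5)c(OCc5ccccc5)c3)[C@H](OCc5ccccc5)C4)c2c(O[Si](C)(C)C(C)(C)C)cc(OCc5ccccc5)cc2OCc5ccccc5
F8 | step 16 | analogue of 23 with 4-pivaloyloxyphenyl (free C8a phenol) | O[C@@H](c1ccc(OC(=O)C(C)(C)C)cc1)[C@H](OCc5ccccc5)[C@@H](c3c(OCc5ccccc5)c(Br)c(OCc5ccccc5)c4c3O[C@H](c3ccc(OCc5ccccc5)c(OCc5ccccc5)c3)[C@H](OCc5ccccc5)C4)c2c(O)cc(OCc5ccccc5)cc2OCc5ccccc5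
F9 | step 16 | (2R,3R,4R)-3,5,7-tris(benzyloxy)-4-(penta-O-benzyl-6-bromoepicatechin-8-yl)-2-(4-pivaloyloxyphenyl)chroman | CC(C)(C)C(=O)Oc1ccc([C@H]2Oc3cc(OCc5ccccc5)cc(OCc5ccccc5)c3[C@H](c3c(OCc5ccccc5)c(Br)c(OCc5ccccc5)c4c3O[C@H](c3ccc(OCc5ccccc5)c(OCc5ccccc5)c3)[C@H](OCc5ccccc5)C4)[C@H]2OCc5ccccc5)cc1
F10 | step 16 | (2R,3R,4R)-3,5,7-tris(benzyloxy)-2-(4-hydroxyphenyl)-4-(penta-O-benzyl-6-bromoepicatechin-8-yl)chroman | Oc1ccc([C@H]2Oc3cc(OCc5ccccc5)cc(OCc5ccccc5)c3[C@H](c3c(OCc5ccccc5)c(Br)c(OCc5ccccc5)c4c3O[C@H](c3ccc(OCc5ccccc5)c(OCc5ccccc5)c3)[C@H](OCc5ccccc5)C4)[C@H]2OCc5ccccc5)cc1
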